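The data are simulated with made-up constants; the scatter is artificial.

**Turnover room.** A precatalyst charge of 0.14 mol% on the left-handed substrate has to turn over 857 times, one turnover being one reagent used per precatalyst charged, before the 1.20 equiv of reagent is consumed. Reagent is the limiting reagent here, so the question is how much of that room 3.0 d uses.

| setting | summer | winter | spring | flask |
|---|---|---|---|---|
| left-handed substrate | 0.14 M | 0.22 M | 0.10 M | 0.10 M |
| right-handed substrate | 0.14 M | 0.22 M | 0.10 M | 0.10 M |
| reagent | 1.2 equiv | 1.2 equiv | 2.4 equiv | 1.20 equiv |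
| precatalyst | 0.14 mol% | 0.14 mol% | 0.14 mol% | 0.14 mol% |
| remark | run made earlier | run made earlier | run made earlier |  |
| time |  |  |  | 3.0 d |

| run | time / h | left-handed product / % | right-handed product / % | left-handed substrate / % |
|---|---|---|---|---|
| summer | 4.00 | 4 | 1 | 47 |
| summer | 10.0 | 2 | 2 | 50 |
| summer | 20.0 | 9 | 3 | 44 |
| summer | 30.0 | 11 | 11 | 36 |
| summer | 40.0 | 13 | 14 | 36 |
| winter | 4.00 | 0 | 3 | 51 |
| winter | 10.0 | 6 | 5 | 51 |
| winter | 20.0 | 10 | 10 | 42 |
| winter | 30.0 | 14 | 17 | 37 |
| winter | 40.0 | 20 | 21 | 34 |
| spring | 3.00 | 0 | 0 | 48 |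
| spring | 6.00 | 2 | 1 | 48 |
| spring | 12.0 | 5 | 5 | 44 |
| spring | 25.0 | 11 | 16 | 38 |
| spring | 40.0 | 18 | 19 | 36 |

(standard deviation of a reading: 2 percentage points)

* excess of left-handed product over right-handed product in the product at 80 min
* excess of left-handed product over right-handed product in the product at 3.0 d
* part of the left-handed substrate and right-handed substrate charged together that has reacted at 3.0 d

- free catalyst is single-handed; left-handed substrate and right-handed substrate are mirror images of each other, charged as a racemate, each of them at the stated concentration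
- an excess is below zero if the other one leads

**Turnover pace.** One reagent is used per product, so the summed products at the last reading of each run give the reagent left. The logarithm of charge over reagent left, per hour and per catalyst charged, reads 76.3 L mol⁻¹ h⁻¹ in summer, 93.3 L mol⁻¹ h⁻¹ in winter and 65.8 L mol⁻¹ h⁻¹ in spring. These are readings with their scatter; their mean, 78.5 L mol⁻¹ h⁻¹, is taken as the turnover pace.

**What matters.** Pace, catalyst charged and time enter as one product. For this flask the spring pace reckons 29.1% reacted and the winter pace 36.6%, so the pace needs knowing well. The left-handed substrate readings do not enter. My own reckoning with the mean gives 32.8%. Turnovers do not tell the hands apart, so this gives no excess.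

**The forecast.** It gives 33% (27% to 39%) reacted, with excesses of 1% at 80 min and 0% at 3.0 d, on these grounds: “These scale with absolute reagent concentration”.

**The result.** The flask reaches 35.0% reacted, with excess −22.8% at 80 min and −0.296% at 3.0 d; 42% of its reagent remains at 3.0 d. The excess at 80 min stands 24 percentage points below the forecast.

    free catalyst + left-handed substrate ⇌ catalyst intermediate A (K = 3.60 L mol⁻¹, k = 79000 L mol⁻¹ h⁻¹)
    free catalyst + right-handed substrate ⇌ catalyst intermediate B (K = 13.0 L mol⁻¹, k = 92000 L mol⁻¹ h⁻¹)
    reagent + catalyst intermediate A → free catalyst + left-handed product (k = 380 L mol⁻¹ h⁻¹)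
    reagent + catalyst intermediate B → free catalyst + right-handed product (k = 190 L mol⁻¹ h⁻¹)
    left-handed product ⇌ right-handed product (k = 0.270 h⁻¹)
    precatalyst → free catalyst (k = 0.0740 h⁻¹)
    free catalyst ⇌ dormant form (K = 0.670, k = 0.0510 h⁻¹)

With 0.056 mol% of precatalyst, the same pace reckons 16.3% reacted, and that neighbouring flask gives 18.7%.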